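**Retrosynthetic overview**

1. Numbering: ring A = C1–C5 and C10; ring B = C5–C10; C4 carries CO2Me and CH3; C8 and C9 carry CH3; the side chain C11–C15 sits on C9. The oxirane is made last, by Sharpless epoxidation of the C13=C14 allylic alcohol.
2. The C1=C10 alkene comes from the C1=C2 alkene of a Diels–Alder adduct by a one-position hydride walk; this erases C10, so both ring-fusion epimers of the adduct converge.
3. Key disconnection: intramolecular Diels–Alder reaction of the acyclic (2Z,8E)-undeca-2,8,10-trienoate 29. C3–C4 and C5–C10 form together, rings A and B close in the same step, and C4 and C5 are set.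
4. Enabling feature: ring A is a cyclohexene whose quaternary C4 carries the ester next to ring-fusion carbon C5. With the alkene at C1=C2 it is the retron of diene C3=C2–C1=C10 and ester-activated dienophile C4=C5, joined by the chain C6–C9 that becomes ring B. The quaternary carbons C4 and C9 confine the later alkene walk to C3–C2–C1–C10.
5. Triene 29 comes from an Ireland–Claisen rearrangement (C8–C9 bond, both stereocentres by chirality transfer from a lactate-derived carbinol), a Still–Gennari olefination and a dehydration; the chain comes from geranyl acetate by Negishi carboalumination. Ring order: A and B together (step 19), oxirane last (step 22).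

Key step: step 19

Remarks on the chemistry: TBS = tert-butyldimethylsilyl, TBDPS = tert-butyldiphenylsilyl. Adduct 30 is carried on as the mixture of its two C10 epimers, because C10 becomes sp2 in step 20.

**Route**

Step 1
Reactants: 1 geranyl acetate
Product: 3 (2E)-3-methyl-6-oxohex-2-en-1-yl acetate, via ozonide 2 (not isolated)
Conditions: O3 (1.0 equiv), CH2Cl2, −78 °C; then PPh3, −78 → 23 °C
Reagents that add atoms: ozone, [O-][O+]=O
Why: Chemoselective ozonolysis with reductive work-up: the 6,7-alkene is the more electron-rich one because the 2,3-alkene is deactivated by the allylic acetate, so one equivalent of ozone should cleave it alone and leave the E-alkene of the future side chain intact.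

Step 2
Reactants: 3 (2E)-3-methyl-6-oxohex-2-en-1-yl acetate
Product: 5 (2E)-3-methylhept-2-en-6-yn-1-ol, via alkynyl acetate 4 (not isolated)
Conditions: MeC(O)C(N2)P(O)(OMe)2, K2CO3, MeOH, 0 → 23 °C
Reagents that add atoms: dimethyl (1-diazo-2-oxopropyl)phosphonate, COP(=O)(OC)C(=[N+]=[N-])C(C)=O
Why: Seyferth–Gilbert homologation in its Ohira–Bestmann form turns the aldehyde into the terminal alkyne (future C9 and C10), and the same K2CO3/MeOH medium methanolyses the acetate; no stereocentre is involved.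

Step 3
Reactants: 5 (2E)-3-methylhept-2-en-6-yn-1-ol
Product: 6 TBDPS ether of 5
Conditions: t-BuPh2SiCl, imidazole, DMF, 23 °C
Reagents that add atoms: tert-butyl(chloro)diphenylsilane, CC(C)(C)[Si](Cl)(c1ccccc1)c1ccccc1
Why: Standard silylation of a primary alcohol; the robust TBDPS ether is meant to survive every step up to step 21.

Step 4
Reactants: 7 methyl (R)-lactate
Product: 8 methyl (2R)-2-(TBS-oxy)propanoate
Conditions: t-BuMe2SiCl, imidazole, DMF, 23 °C
Reagents that add atoms: tert-butyl(chloro)dimethylsilane, CC(C)(C)[Si](C)(C)Cl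
Why: Standard silylation; the non-chelating silyl ether is what enforces Felkin–Anh control in step 8.

Step 5
Reactants: 8 methyl (2R)-2-(TBS-oxy)propanoate
Product: 10 (2R)-2-(TBS-oxy)propanal, via aluminium hemiacetal 9 (not isolated)
Conditions: i-Bu2AlH (1.05 equiv), CH2Cl2, −78 °C; then aq. potassium sodium tartrate
Reagents that add atoms: diisobutylaluminium hydride, CC(C)C[AlH]CC(C)C (aluminium retained only in 9)
Why: Partial reduction of an ester to the aldehyde through the tetrahedral aluminium hemiacetal that is stable at −78 °C; the α-stereocentre is not touched.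

Step 6
Reactants: 6 TBDPS ether of 5; 10 (2R)-2-(TBS-oxy)propanal
Product: 13 allylic alcohol (both carbinol epimers), via alkenylalane 11 (not isolated), via lithium alkenylalanate 12 (not isolated)
Conditions: Me3Al (2 equiv), Cp2ZrCl2 (20 mol %), CH2Cl2, 0 → 23 °C; volatiles removed; n-BuLi, THF, −78 °C; then 10, −78 → 0 °C
Reagents that add atoms: trimethylaluminium, C[Al](C)C; n-butyllithium, [Li]CCCC (butyl retained only in 12)
Why: Zr-catalysed Negishi carboalumination adds CH3 and Al syn across the terminal alkyne with CH3 on the internal carbon, which fixes the E-trisubstituted C9=C10 alkene, and the derived alanate transfers its alkenyl group to the aldehyde; the new carbinol centre (C1) needs no control because step 7 removes it.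

Step 7
Reactants: 13 allylic alcohol (both carbinol epimers)
Product: 14 enone
Conditions: Dess–Martin periodinane, CH2Cl2, 0 → 23 °C
Reagents that add atoms: none
Why: Dess–Martin oxidation of a secondary allylic alcohol under non-basic conditions, which should merge both carbinol epimers and leave the α-silyloxy stereocentre intact.

Step 8
Reactants: 14 enone
Product: 15 (2R,3R)-syn alcohol
Conditions: LiBH(s-Bu)3, THF, −78 °C; then H2O
Reagents that add atoms: none
Why: 1,2-Reduction of a β,β-disubstituted enone by a bulky hydride under Felkin–Anh control (hydride anti to the C–OSi bond) should set the carbinol centre (C1 of the target numbering) as R, syn to the silyloxy group.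

Step 9
Reactants: 15 (2R,3R)-syn alcohol
Product: 16 propanoate of 15
Conditions: (EtCO)2O, Et3N, DMAP (10 mol %), CH2Cl2, 23 °C
Reagents that add atoms: propanoic anhydride, CCC(=O)OC(=O)CC
Why: DMAP-catalysed acylation with retention at the carbinol carbon; the acyl group supplies C7, C8 and the C8 methyl group.

Step 10
Reactants: 16 propanoate of 15
Product: 19 Claisen acid, via silyl ketene acetal 17 (not isolated), via trimethylsilyl ester 18 (not isolated)
Conditions: LiN(i-Pr)2, THF–DMPU (4:1), −78 °C; Me3SiCl; −78 → 60 °C; then aq. citric acid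
Reagents that add atoms: chlorotrimethylsilane, C[Si](C)(C)Cl (silicon retained only in 17 and 18)
Why: Ireland–Claisen rearrangement: enolisation in THF–DMPU gives the Z-silyl ketene acetal, which rearranges through a chair with the CH(CH3)OTBS group of the carbinol carbon equatorial, so that the carbinol configuration is transferred to the quaternary C9, the Z-ketene acetal/E-alkene pairing sets C8 relative to C9 (both methyl groups on the same face of the future ring B), and the new C10=C1 alkene is E.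

Step 11
Reactants: 19 Claisen acid
Product: 20 primary alcohol
Conditions: LiAlH4, Et2O, 0 → 23 °C
Reagents that add atoms: none
Why: Hydride reduction of the carboxylic acid to the primary alcohol (C7); silyl ethers and alkenes are inert and C8 is not epimerised.

Step 12
Reactants: 20 primary alcohol
Product: 21 primary iodide
Conditions: I2, PPh3, imidazole, CH2Cl2, 0 → 23 °C
Reagents that add atoms: iodine, [I][I]
Why: Appel-type iodination of a primary alcohol by SN2 displacement of the alkoxyphosphonium ion; no stereocentre is affected.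

Step 13
Reactants: 21 primary iodide
Product: 22 nitrile
Conditions: MeCN, n-BuLi, THF, −78 °C; then 21, DMPU, −78 → 0 °C
Reagents that add atoms: acetonitrile, CC#N
Why: SN2 alkylation of lithiated acetonitrile by the primary iodide adds C6 and C5 in one step; DMPU and low temperature are meant to favour substitution over E2 at this β-branched centre.

Step 14
Reactants: 22 nitrile
Product: 24 aldehyde, via N-aluminio aldimine 23 (not isolated)
Conditions: i-Bu2AlH, toluene, −78 °C; then aq. tartaric acid, 0 °C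
Reagents that add atoms: diisobutylaluminium hydride, CC(C)C[AlH]CC(C)C (aluminium retained only in 23); water, O
Why: Half-reduction of the nitrile to the N-aluminio imine and hydrolysis give the C5 aldehyde; the imine salt cannot be reduced further at −78 °C.

Step 15
Reactants: 25 methyl 2-[bis(2,2,2-trifluoroethoxy)phosphoryl]acetate
Product: 26 methyl 2-[bis(2,2,2-trifluoroethoxy)phosphoryl]propanoate
Conditions: t-BuOK, THF, 0 °C; then MeI, 0 → 23 °C
Reagents that add atoms: iodomethane, CI
Why: C-Alkylation of the stabilised phosphonate carbanion gives the α-methyl Still–Gennari reagent; its stereocentre is irrelevant because it becomes sp2 in step 16.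

Step 16
Reactants: 24 aldehyde; 26 methyl 2-[bis(2,2,2-trifluoroethoxy)phosphoryl]propanoate
Product: 27 Z-enoate
Conditions: KN(SiMe3)2, 18-crown-6, THF, −78 °C
Reagents that add atoms: none
Why: Still–Gennari olefination: fast, irreversible elimination from the adduct of the trifluoroethyl phosphonate under dissociating conditions should give the Z-trisubstituted enoate (CO2Me cis to C6), the geometry that fixes C4 relative to C5 in step 19.

Step 17
Reactants: 27 Z-enoate
Product: 28 secondary allylic alcohol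
Conditions: HF·pyridine, pyridine, THF, 0 → 23 °C
Reagents that add atoms: none
Why: Selective desilylation: buffered HF cleaves the secondary TBS ether much faster than the primary TBDPS ether, and the Z-enoate is not exposed to base.

Step 18
Reactants: 28 secondary allylic alcohol
Product: 29 (2Z,8E)-triene ester
Conditions: Ph2S[OC(CF3)2Ph]2, CH2Cl2, 0 → 23 °C
Reagents that add atoms: none
Why: Sulfurane-mediated dehydration: the alkoxysulfonium ion can lose a proton only from the adjacent CH3 group (C1 is sp2), which gives the terminal C2=C3 alkene in conjugation with the E C10=C1 alkene.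

Step 19
Reactants: 29 (2Z,8E)-triene ester
Product: 30 Diels–Alder adduct (C10 epimers)
Conditions: toluene (5 mM), BHT (5 mol %), 175 °C, sealed tube
Reagents that add atoms: none
Why: Thermal type 1 intramolecular Diels–Alder reaction (concerted, asynchronous, normal electron demand) of the diene C3=C2–C1=C10 with the ester-activated C4=C5 alkene, the known cyclisation mode of 2,8,10-undecatrienoates to octalins, helped here by the quaternary C9 in the tether. Ring A is closed by the [4+2] bond pair C3–C4/C5–C10, and ring B at the same time by the C5–C10 bond through the C6–C9 tether in a chair-like six-membered array. C4 and C5 are set relative to each other stereospecifically by suprafacial addition to the Z-enoate, which places CO2Me cis to C6 and the C4 methyl cis to H-5. C5 (and with it C4) is set relative to C8/C9 by the tether chair that keeps the C8 methyl equatorial and the C9 methyl axial: only transition states with C4 pseudo-equatorial (H-5 axial, on the face of both methyl groups) avoid a 1,3-diaxial clash between C4 and the axial C9 methyl, in the endo as in the exo mode. C10 is formed without control, which is harmless because step 20 makes it sp2. The step therefore needs only π-facial selectivity, supplied by the C8/C9 stereodiad, and retention of the Z-enoate geometry, for which a non-acidic, radical-inhibited medium is chosen.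

Step 20
Reactants: 30 Diels–Alder adduct (C10 epimers)
Product: 31 C1=C10 alkene
Conditions: RuHCl(CO)(PPh3)3 (5 mol %), toluene, 110 °C
Reagents that add atoms: none
Why: Ruthenium hydride-catalysed positional alkene isomerisation (insertion/β-hydride elimination): the hydride can walk the double bond only along C3–C2–C1–C10, because C4 is quaternary and a move to C5=C10 would need a tertiary C10–Ru alkyl next to quaternary C9, so the trisubstituted C1=C10 alkene should accumulate as the most stable isomer of this set; C10 becomes sp2, both epimers of 30 converge and no stereocentre is created.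

Step 21
Reactants: 31 C1=C10 alkene
Product: 32 allylic alcohol
Conditions: Bu4NF, THF, 0 → 23 °C
Reagents that add atoms: none
Why: Fluoride-induced cleavage of the TBDPS ether frees the allylic alcohol; the hindered ester on quaternary C4 is inert.

Step 22
Reactants: 32 allylic alcohol
Product: 33 target
Conditions: Ti(OiPr)4 (10 mol %), D-(−)-diisopropyl tartrate (12 mol %), t-BuOOH, 4 Å molecular sieves, CH2Cl2, −20 °C
Reagents that add atoms: tert-butyl hydroperoxide, CC(C)(C)OO
Why: Sharpless asymmetric epoxidation: only the allylic alcohol alkene binds to titanium, and D-(−)-tartrate should deliver oxygen to the face that gives the (13R,14R)-epoxide (the mirror-image sense to that of L-(+)-tartrate with E-3-methylalk-2-en-1-ols), while the ring alkene is untouched.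

**Compound list**

1 | geranyl acetate, (2E)-3,7-dimethylocta-2,6-dien-1-yl acetate | CC(C)=CCC/C(C)=C/COC(C)=O | starting material
2 | (2E)-5-(5,5-dimethyl-1,2,4-trioxolan-3-yl)-3-methylpent-2-en-1-yl acetate (racemic at the ring carbon) | CC1(C)OOC(CC/C(C)=C/COC(C)=O)O1 | intermediate (not isolated)
3 | (2E)-3-methyl-6-oxohex-2-en-1-yl acetate | O=CCC/C(C)=C/COC(C)=O | intermediate
4 | (2E)-3-methylhept-2-en-6-yn-1-yl acetate | C#CCC/C(C)=C/COC(C)=O | intermediate (not isolated)
5 | (2E)-3-methylhept-2-en-6-yn-1-ol | C#CCC/C(C)=C/CO | intermediate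
6 | tert-butyl{[(2E)-3-methylhept-2-en-6-yn-1-yl]oxy}diphenylsilane | C#CCC/C(C)=C/CO[Si](c1ccccc1)(c1ccccc1)C(C)(C)C | intermediate
7 | methyl (2R)-2-hydroxypropanoate (methyl (R)-lactate) | C[C@@H](O)C(=O)OC | starting material
8 | methyl (2R)-2-[(tert-butyldimethylsilyl)oxy]propanoate | C[C@@H](O[Si](C)(C)C(C)(C)C)C(=O)OC | intermediate
9 | diisobutylaluminium hemiacetal of 8 (hemiacetal carbon undefined) | C[C@@H](O[Si](C)(C)C(C)(C)C)C(OC)O[Al](CC(C)C)CC(C)C | intermediate (not isolated)
10 | (2R)-2-[(tert-butyldimethylsilyl)oxy]propanal | C[C@@H](O[Si](C)(C)C(C)(C)C)C=O | intermediate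
11 | [(1E,5E)-7-(TBDPS-oxy)-2,5-dimethylhepta-1,5-dien-1-yl]dimethylalumane | C[Al](C)/C=C(\C)CC/C(C)=C/CO[Si](c1ccccc1)(c1ccccc1)C(C)(C)C | intermediate (not isolated)
12 | lithium butyl[(1E,5E)-7-(TBDPS-oxy)-2,5-dimethylhepta-1,5-dien-1-yl]dimethylaluminate | [Li+].CCCC[Al-](C)(C)/C=C(\C)CC/C(C)=C/CO[Si](c1ccccc1)(c1ccccc1)C(C)(C)C | intermediate (not isolated)
13 | (2R,4E,8E)-2-(TBS-oxy)-10-(TBDPS-oxy)-5,8-dimethyldeca-4,8-dien-3-ol, both C3 epimers (C3 undefined in the SMILES) | C[C@@H](O[Si](C)(C)C(C)(C)C)C(O)/C=C(\C)CC/C(C)=C/CO[Si](c1ccccc1)(c1ccccc1)C(C)(C)C | intermediate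
14 | (2R,4E,8E)-2-(TBS-oxy)-10-(TBDPS-oxy)-5,8-dimethyldeca-4,8-dien-3-one | C[C@@H](O[Si](C)(C)C(C)(C)C)C(=O)/C=C(\C)CC/C(C)=C/CO[Si](c1ccccc1)(c1ccccc1)C(C)(C)C | intermediate
15 | (2R,3R,4E,8E)-2-(TBS-oxy)-10-(TBDPS-oxy)-5,8-dimethyldeca-4,8-dien-3-ol | C[C@@H](O[Si](C)(C)C(C)(C)C)[C@H](O)/C=C(\C)CC/C(C)=C/CO[Si](c1ccccc1)(c1ccccc1)C(C)(C)C | intermediate
16 | (2R,3R,4E,8E)-2-(TBS-oxy)-10-(TBDPS-oxy)-5,8-dimethyldeca-4,8-dien-3-yl propanoate | C[C@@H](O[Si](C)(C)C(C)(C)C)[C@H](OC(=O)CC)/C=C(\C)CC/C(C)=C/CO[Si](c1ccccc1)(c1ccccc1)C(C)(C)C | intermediate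
17 | (Z)-trimethylsilyl ketene acetal of 16 | C/C=C(\O[Si](C)(C)C)O[C@@H]([C@@H](C)O[Si](C)(C)C(C)(C)C)/C=C(\C)CC/C(C)=C/CO[Si](c1ccccc1)(c1ccccc1)C(C)(C)C | intermediate (not isolated)
18 | trimethylsilyl ester of 19 | C[Si](C)(C)OC(=O)[C@@H](C)[C@](C)(CC/C(C)=C/CO[Si](c1ccccc1)(c1ccccc1)C(C)(C)C)/C=C/[C@@H](C)O[Si](C)(C)C(C)(C)C | intermediate (not isolated)
19 | (2S,3R,4E,6R)-6-(TBS-oxy)-3-[(3E)-5-(TBDPS-oxy)-3-methylpent-3-en-1-yl]-2,3-dimethylhept-4-enoic acid | OC(=O)[C@@H](C)[C@](C)(CC/C(C)=C/CO[Si](c1ccccc1)(c1ccccc1)C(C)(C)C)/C=C/[C@@H](C)O[Si](C)(C)C(C)(C)C | intermediate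
20 | (2S,3R,4E,6R)-6-(TBS-oxy)-3-[(3E)-5-(TBDPS-oxy)-3-methylpent-3-en-1-yl]-2,3-dimethylhept-4-en-1-ol | OC[C@@H](C)[C@](C)(CC/C(C)=C/CO[Si](c1ccccc1)(c1ccccc1)C(C)(C)C)/C=C/[C@@H](C)O[Si](C)(C)C(C)(C)C | intermediate
21 | (2S,3R,4E,6R)-1-iodo-6-(TBS-oxy)-3-[(3E)-5-(TBDPS-oxy)-3-methylpent-3-en-1-yl]-2,3-dimethylhept-4-ene | IC[C@@H](C)[C@](C)(CC/C(C)=C/CO[Si](c1ccccc1)(c1ccccc1)C(C)(C)C)/C=C/[C@@H](C)O[Si](C)(C)C(C)(C)C | intermediate
22 | (4R,5S,6E,8R)-8-(TBS-oxy)-5-[(3E)-5-(TBDPS-oxy)-3-methylpent-3-en-1-yl]-4,5-dimethylnon-6-enenitrile | N#CCC[C@@H](C)[C@](C)(CC/C(C)=C/CO[Si](c1ccccc1)(c1ccccc1)C(C)(C)C)/C=C/[C@@H](C)O[Si](C)(C)C(C)(C)C | intermediate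
23 | N-(diisobutylalumanyl) aldimine of 24 | CC(C)C[Al](CC(C)C)N=CCC[C@@H](C)[C@](C)(CC/C(C)=C/CO[Si](c1ccccc1)(c1ccccc1)C(C)(C)C)/C=C/[C@@H](C)O[Si](C)(C)C(C)(C)C | intermediate (not isolated)
24 | (4R,5S,6E,8R)-8-(TBS-oxy)-5-[(3E)-5-(TBDPS-oxy)-3-methylpent-3-en-1-yl]-4,5-dimethylnon-6-enal | O=CCC[C@@H](C)[C@](C)(CC/C(C)=C/CO[Si](c1ccccc1)(c1ccccc1)C(C)(C)C)/C=C/[C@@H](C)O[Si](C)(C)C(C)(C)C | intermediate
25 | methyl 2-[bis(2,2,2-trifluoroethoxy)phosphoryl]acetate | COC(=O)CP(=O)(OCC(F)(F)F)OCC(F)(F)F | starting material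
26 | methyl 2-[bis(2,2,2-trifluoroethoxy)phosphoryl]propanoate (racemic) | COC(=O)C(C)P(=O)(OCC(F)(F)F)OCC(F)(F)F | intermediate
27 | methyl (2Z,6R,7S,8E,10R)-10-(TBS-oxy)-7-[(3E)-5-(TBDPS-oxy)-3-methylpent-3-en-1-yl]-2,6,7-trimethylundeca-2,8-dienoate | COC(=O)/C(C)=C\CC[C@@H](C)[C@](C)(CC/C(C)=C/CO[Si](c1ccccc1)(c1ccccc1)C(C)(C)C)/C=C/[C@@H](C)O[Si](C)(C)C(C)(C)C | intermediate
28 | methyl (2Z,6R,7S,8E,10R)-10-hydroxy-7-[(3E)-5-(TBDPS-oxy)-3-methylpent-3-en-1-yl]-2,6,7-trimethylundeca-2,8-dienoate | COC(=O)/C(C)=C\CC[C@@H](C)[C@](C)(CC/C(C)=C/CO[Si](c1ccccc1)(c1ccccc1)C(C)(C)C)/C=C/[C@@H](C)O | intermediate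
29 | methyl (2Z,6R,7S,8E)-7-[(3E)-5-(TBDPS-oxy)-3-methylpent-3-en-1-yl]-2,6,7-trimethylundeca-2,8,10-trienoate | COC(=O)/C(C)=C\CC[C@@H](C)[C@](C)(CC/C(C)=C/CO[Si](c1ccccc1)(c1ccccc1)C(C)(C)C)/C=C/C=C | intermediate
30 | methyl (1S,5S,6R,8aR)-5-[(3E)-5-(TBDPS-oxy)-3-methylpent-3-en-1-yl]-1,5,6-trimethyl-1,2,4a,5,6,7,8,8a-octahydronaphthalene-1-carboxylate, both C4a (= C10) epimers (C4a undefined in the SMILES) | COC(=O)[C@@]1(C)CC=CC2[C@H]1CC[C@@H](C)[C@]2(C)CC/C(C)=C/CO[Si](c1ccccc1)(c1ccccc1)C(C)(C)C | intermediate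
31 | methyl (1S,5S,6R,8aR)-5-[(3E)-5-(TBDPS-oxy)-3-methylpent-3-en-1-yl]-1,5,6-trimethyl-1,2,3,5,6,7,8,8a-octahydronaphthalene-1-carboxylate | COC(=O)[C@@]1(C)CCC=C2[C@H]1CC[C@@H](C)[C@]2(C)CC/C(C)=C/CO[Si](c1ccccc1)(c1ccccc1)C(C)(C)C | intermediate
32 | methyl (1S,5S,6R,8aR)-5-[(3E)-5-hydroxy-3-methylpent-3-en-1-yl]-1,5,6-trimethyl-1,2,3,5,6,7,8,8a-octahydronaphthalene-1-carboxylate | COC(=O)[C@@]1(C)CCC=C2[C@H]1CC[C@@H](C)[C@]2(C)CC/C(C)=C/CO | intermediate
33 | methyl (1S,5S,6R,8aR)-5-{2-[(2R,3R)-3-(hydroxymethyl)-2-methyloxiran-2-yl]ethyl}-1,5,6-trimethyl-1,2,3,5,6,7,8,8a-octahydronaphthalene-1-carboxylate | COC(=O)[C@@]1(C)CCC=C2[C@H]1CC[C@@H](C)[C@]2(C)CC[C@@]1(C)O[C@@H]1CO | target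

**Step count and risks**

Total step count: 22. Longest linear sequence: 19 steps (steps 1–3, 6–14 and 16–22).

Steps most likely to fail:

1. Step 20. The hydride walk may not stop cleanly: migration beyond C1=C10 into the ring fusion if an allyl-hydride pathway intervenes, incomplete equilibration, or isomerisation of the side-chain allylic silyl ether to an enol ether. The fallback sets out from 28 and returns at 31; it fixes the alkene position by oxygen instead of by equilibration. Alcohol 28 is oxidised with Dess–Martin periodinane to the methyl enone F1. Soft enolisation (t-BuMe2SiOTf, Et3N, CH2Cl2) gives the 2-silyloxy diene F2, which should undergo the same intramolecular Diels–Alder reaction at 110–130 °C to the silyl enol ether F3 (C1=C2, both C10 epimers). Saegusa–Ito oxidation with Pd(OAc)2 can lose hydrogen only from C10 and should give the C1=C10 enone F4 from both epimers. The C2 carbonyl is then removed through the 1,3-dithiolane F5 (HSCH2CH2SH, BF3·OEt2) and Raney nickel desulfurisation, which gives 31.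

2. Step 19. π-Facial discrimination may be insufficient at 175 °C, or the Z-geometry of the enoate may erode before cyclisation (reversible 1,5-hydrogen shift to the dienol), which would scramble C4. The fallback sets out from 29 and returns at 30; it uses a more reactive dienophile that should cyclise far below this temperature. Ester 29 is reduced with i-Bu2AlH to the Z-allylic alcohol F6 and oxidised with Dess–Martin periodinane to the Z-enal F7, which is used at once. The enal should cyclise at 60–80 °C in toluene to the aldehyde adduct F8. Pinnick oxidation (NaClO2, NaH2PO4, 2-methylbut-2-ene) gives the acid F9, and Me3SiCHN2 in MeOH returns methyl ester 30.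

3. Step 13. SN2 displacement at the β-branched iodide next to the quaternary centre may be slow, with competing E2 elimination by the basic nitrile anion. The fallback sets out from 20 and returns at 24; it extends the chain by olefination and conjugate reduction instead of alkylation. Alcohol 20 is oxidised with Dess–Martin periodinane to the aldehyde F10, a Wittig reaction with Ph3P=CHCHO gives the E-enal F11, and chemoselective 1,4-reduction with [(Ph3P)CuH]6, which leaves isolated alkenes alone, gives aldehyde 24.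

**Further compounds**

F1 | step 20 | methyl (2Z,6R,7S,8E)-7-[(3E)-5-(TBDPS-oxy)-3-methylpent-3-en-1-yl]-2,6,7-trimethyl-10-oxoundeca-2,8-dienoate | COC(=O)/C(C)=C\CC[C@@H](C)[C@](C)(CC/C(C)=C/CO[Si](c1ccccc1)(c1ccccc1)C(C)(C)C)/C=C/C(C)=O
F2 | step 20 | methyl (2Z,6R,7S,8E)-10-(TBS-oxy)-7-[(3E)-5-(TBDPS-oxy)-3-methylpent-3-en-1-yl]-2,6,7-trimethylundeca-2,8,10-trienoate | COC(=O)/C(C)=C\CC[C@@H](C)[C@](C)(CC/C(C)=C/CO[Si](c1ccccc1)(c1ccccc1)C(C)(C)C)/C=C/C(=C)O[Si](C)(C)C(C)(C)C
F3 | step 20 | methyl (1S,5S,6R,8aR)-3-(TBS-oxy)-5-[(3E)-5-(TBDPS-oxy)-3-methylpent-3-en-1-yl]-1,5,6-trimethyl-1,2,4a,5,6,7,8,8a-octahydronaphthalene-1-carboxylate, both C4a epimers | COC(=O)[C@@]1(C)CC(O[Si](C)(C)C(C)(C)C)=CC2[C@H]1CC[C@@H](C)[C@]2(C)CC/C(C)=C/CO[Si](c1ccccc1)(c1ccccc1)C(C)(C)C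
F4 | step 20 | methyl (1S,5S,6R,8aR)-5-[(3E)-5-(TBDPS-oxy)-3-methylpent-3-en-1-yl]-1,5,6-trimethyl-3-oxo-1,2,3,5,6,7,8,8a-octahydronaphthalene-1-carboxylate | COC(=O)[C@@]1(C)CC(=O)C=C2[C@H]1CC[C@@H](C)[C@]2(C)CC/C(C)=C/CO[Si](c1ccccc1)(c1ccccc1)C(C)(C)C
F5 | step 20 | 1,3-dithiolane (ethane-1,2-diyl dithioketal at C3 of the naphthalene numbering) of F4 | COC(=O)[C@@]1(C)CC3(SCCS3)C=C2[C@H]1CC[C@@H](C)[C@]2(C)CC/C(C)=C/CO[Si](c1ccccc1)(c1ccccc1)C(C)(C)C
F6 | step 19 | (2Z,6R,7S,8E)-7-[(3E)-5-(TBDPS-oxy)-3-methylpent-3-en-1-yl]-2,6,7-trimethylundeca-2,8,10-trien-1-ol | OC/C(C)=C\CC[C@@H](C)[C@](C)(CC/C(C)=C/CO[Si](c1ccccc1)(c1ccccc1)C(C)(C)C)/C=C/C=C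
F7 | step 19 | (2Z,6R,7S,8E)-7-[(3E)-5-(TBDPS-oxy)-3-methylpent-3-en-1-yl]-2,6,7-trimethylundeca-2,8,10-trienal | O=C/C(C)=C\CC[C@@H](C)[C@](C)(CC/C(C)=C/CO[Si](c1ccccc1)(c1ccccc1)C(C)(C)C)/C=C/C=C
F8 | step 19 | (1S,5S,6R,8aR)-5-[(3E)-5-(TBDPS-oxy)-3-methylpent-3-en-1-yl]-1,5,6-trimethyl-1,2,4a,5,6,7,8,8a-octahydronaphthalene-1-carbaldehyde, both C4a epimers | O=C[C@@]1(C)CC=CC2[C@H]1CC[C@@H](C)[C@]2(C)CC/C(C)=C/CO[Si](c1ccccc1)(c1ccccc1)C(C)(C)C
F9 | step 19 | (1S,5S,6R,8aR)-5-[(3E)-5-(TBDPS-oxy)-3-methylpent-3-en-1-yl]-1,5,6-trimethyl-1,2,4a,5,6,7,8,8a-octahydronaphthalene-1-carboxylic acid, both C4a epimers | OC(=O)[C@@]1(C)CC=CC2[C@H]1CC[C@@H](C)[C@]2(C)CC/C(C)=C/CO[Si](c1ccccc1)(c1ccccc1)C(C)(C)C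
F10 | step 13 | (2S,3R,4E,6R)-6-(TBS-oxy)-3-[(3E)-5-(TBDPS-oxy)-3-methylpent-3-en-1-yl]-2,3-dimethylhept-4-enal | O=C[C@@H](C)[C@](C)(CC/C(C)=C/CO[Si](c1ccccc1)(c1ccccc1)C(C)(C)C)/C=C/[C@@H](C)O[Si](C)(C)C(C)(C)C
F11 | step 13 | (2E,4R,5R,6E,8R)-8-(TBS-oxy)-5-[(3E)-5-(TBDPS-oxy)-3-methylpent-3-en-1-yl]-4,5-dimethylnona-2,6-dienal | O=C/C=C/[C@@H](C)[C@](C)(CC/C(C)=C/CO[Si](c1ccccc1)(c1ccccc1)C(C)(C)C)/C=C/[C@@H](C)O[Si](C)(C)C(C)(C)C
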